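The 14-membered carbocycle is opened at the C12–C13 single bond, where the methyl-bearing end of the Z C11=C12 alkene meets the two-carbon arm C13–C14 that hangs from C1, the only stereocentre. One intramolecular alkyl–alkenyl Suzuki–Miyaura coupling makes this bond, closes the ring and passes the geometry of the iodide on to the ring alkene. Its substrate is an open chain with a primary C13 boron group (built as the pinacol ester, cyclised as the trifluoroborate), a Z C12 alkenyl iodide, the Z C3=C4 enoate and the E C7=C8 alkene. C1 comes unchanged from (R)-limonene; a Still–Gennari olefination joins the two halves.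

Key step: step 19

Atom numbering: ring C1 (CH with the side chain), C2, C3=C4 (C4 bears CO2Me), C5, C6, C7=C8 (C8 bears CH3), C9, C10, C11=C12 (C12 bears CH3), C13, C14. Side chain C15(=C16H2), C17, C18, C19, C20 (carbinol).
Remark on carbon count: a geranyl unit supplies only C6–C11 with the C8 methyl, and the phosphonoacetate only C4 with the ester, so C5 is added by methylenation and hydroboration (steps 13 and 14).
Remark on the boron group: a primary alkyl pinacol boronate hands its alkyl group to palladium slowly. It therefore serves as the robust carrier through the olefination and is exchanged for the trifluoroborate just before ring closure. Carbonate is used as base to spare the methyl ester.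
Remark on protection: the C20 carbinol must be masked only against the allyllithium of step 3. The silyl ether falls in step 4, so the ring closure delivers the target itself.
Assumption: (R)-limonene of high enantiomeric purity and geranyl acetate free of the neryl isomer are bought; C1 of the target is R, the same spatial arrangement as C4 of (R)-limonene.

Step 1
Reactants: 1 3-methylbutane-1,3-diol
Product: 2 4-bromo-2-methylbutan-2-ol
Conditions: CBr4, PPh3, CH2Cl2, 0 °C
Reagents that add atoms: carbon tetrabromide, BrC(Br)(Br)Br
Why: The Appel bromination runs through SN2 displacement of an alkoxyphosphonium ion, a path open to the primary but not to the tertiary hydroxyl group.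

Step 2
Reactants: 2 4-bromo-2-methylbutan-2-ol
Product: 3 [(4-bromo-2-methylbutan-2-yl)oxy]triethylsilane
Conditions: Et3SiOTf, 2,6-lutidine, CH2Cl2, 0 °C
Reagents that add atoms: triethylsilyl trifluoromethanesulfonate, CC[Si](CC)(CC)OS(=O)(=O)C(F)(F)F
Why: Silylation with a silyl triflate and a hindered base is the standard way to cap a tertiary alcohol, and the triethylsilyl group resists attack at silicon by the carbanion of the next step.

Step 3
Reactants: 4 (R)-(+)-limonene; 3 [(4-bromo-2-methylbutan-2-yl)oxy]triethylsilane
Product: 6 triethyl({2-methyl-6-[(1R)-4-methylcyclohex-3-en-1-yl]hept-6-en-2-yl}oxy)silane, via 10-lithiolimonene 5 (not isolated)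
Conditions: 4 (excess), nBuLi, TMEDA, hexane, rt; then 3, THF, −78 °C → rt
Reagents that add atoms: none
Why: nBuLi·TMEDA metalates the isopropenyl methyl group kinetically, the 2-substituted allyllithium has two equivalent termini so that SN2 alkylation by the primary bromide can give only one skeleton (C17–C18 bond), and the ring CH that becomes C1 is not touched.

Step 4
Reactants: 6 triethyl({2-methyl-6-[(1R)-4-methylcyclohex-3-en-1-yl]hept-6-en-2-yl}oxy)silane
Product: 8 (5R)-5-(2,2-dimethoxyethyl)-10-hydroxy-10-methyl-6-methylideneundecan-2-one, via silylated keto aldehyde 7 (not isolated)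
Conditions: O3, CH2Cl2/MeOH, Sudan Red 7B end point, −78 °C; Me2S, −78 °C → rt; then CH(OMe)3 (slight excess), TsOH·H2O (cat.), rt; NaHCO3
Reagents that add atoms: ozone, [O-][O+]=O; trimethyl orthoformate, COC(OC)OC
Why: Electrophilic ozone attacks the trisubstituted ring alkene ahead of the 1,1-disubstituted C15=C16 alkene (Criegee ozonolysis stopped at the dye end point), and acid methanolysis then acetalises only the aldehyde, leaves the less electrophilic methyl ketone and strips the now superfluous silyl ether.

Step 5
Reactants: 8 (5R)-5-(2,2-dimethoxyethyl)-10-hydroxy-10-methyl-6-methylideneundecan-2-one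
Product: 9 (4R)-4-(2,2-dimethoxyethyl)-9-hydroxy-9-methyl-5-methylidenedecanoic acid
Conditions: Br2, NaOH, H2O/dioxane (NaOBr preformed), 0 °C, dark; Na2SO3; 1 M HCl to pH 4, 0 °C
Reagents that add atoms: sodium hydroxide, [Na+].[OH-]
Why: The haloform reaction brominates the CH3 of the methyl ketone exhaustively and hydroxide then expels tribromomethanide, while alkene, acetal and tertiary alcohol are inert to hypobromite at high pH as long as the oxidant is destroyed before acidification.

Step 6
Reactants: 9 (4R)-4-(2,2-dimethoxyethyl)-9-hydroxy-9-methyl-5-methylidenedecanoic acid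
Product: 10 1,3-dioxoisoindolin-2-yl (4R)-4-(2,2-dimethoxyethyl)-9-hydroxy-9-methyl-5-methylidenedecanoate
Conditions: N-hydroxyphthalimide, DIC, DMAP (cat.), CH2Cl2, rt
Reagents that add atoms: N-hydroxyphthalimide, O=C1c2ccccc2C(=O)N1O
Why: Carbodiimide (Steglich-type) esterification acylates the acidic N-hydroxy group quickly, whereas the hindered tertiary alcohol does not compete.

Step 7
Reactants: 10 1,3-dioxoisoindolin-2-yl (4R)-4-(2,2-dimethoxyethyl)-9-hydroxy-9-methyl-5-methylidenedecanoate
Product: 11 (7R)-9,9-dimethoxy-2-methyl-6-methylidene-7-[2-(4,4,5,5-tetramethyl-1,3,2-dioxaborolan-2-yl)ethyl]nonan-2-ol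
Conditions: B2pin2, Cu(acac)2 (30 mol %), LiOH·H2O, MgCl2, dioxane/DMF, rt
Reagents that add atoms: bis(pinacolato)diboron, CC1(C)OB(OC1(C)C)B1OC(C)(C)C(C)(C)O1
Why: In this copper-catalysed decarboxylative borylation of a redox-active ester a boryl–copper species reduces the N-acyloxyphthalimide, loss of CO2 leaves the primary C13 radical, and its capture at copper should outrun the disfavoured 4-exo or 5-endo attack on C15=C16 and the polarity-mismatched hydrogen shift from the acetal.

Step 8
Reactants: 11 (7R)-9,9-dimethoxy-2-methyl-6-methylidene-7-[2-(4,4,5,5-tetramethyl-1,3,2-dioxaborolan-2-yl)ethyl]nonan-2-ol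
Product: 12 (3R)-8-hydroxy-8-methyl-4-methylidene-3-[2-(4,4,5,5-tetramethyl-1,3,2-dioxaborolan-2-yl)ethyl]nonanal
Conditions: 1 M HCl, THF, 0 °C → rt
Reagents that add atoms: water, O
Why: Acid-catalysed hydrolysis of a dimethyl acetal is fast under conditions that the pinacol boronate, the tertiary alcohol and the alkene tolerate, and C1 lies β to the aldehyde and cannot epimerise by enolisation.

Step 9
Reactants: 13 geranyl acetate
Product: 14 (2E)-3-methyl-6-oxohex-2-en-1-yl acetate
Conditions: O3, CH2Cl2/MeOH, Sudan Red 7B end point, −78 °C; Me2S, −78 °C → rt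
Reagents that add atoms: ozone, [O-][O+]=O
Why: In this selective Criegee ozonolysis the allylic acetoxy group lowers the nucleophilicity of the future C7=C8 alkene, so ozone consumes the terminal isopropylidene alkene first and frees C11 as the aldehyde.

Step 10
Reactants: 14 (2E)-3-methyl-6-oxohex-2-en-1-yl acetate
Product: 15 (2E,6Z)-7-iodo-3-methylocta-2,6-dien-1-yl acetate
Conditions: EtPPh3I, nBuLi, THF, rt; I2, −78 °C; NaN(SiMe3)2, −20 °C; then 14, −78 °C → −20 °C
Reagents that add atoms: ethyltriphenylphosphonium iodide, CC[P+](c1ccccc1)(c1ccccc1)c1ccccc1.[I-]; iodine, II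
Why: The Stork–Zhao-type Wittig olefination with the α-iodo ylide Ph3P=C(I)CH3 is kinetically controlled at low temperature and places iodine cis to the chain, which should give the Z C11=C12 alkenyl iodide while the acetate and the C7=C8 alkene are left alone.

Step 11
Reactants: 15 (2E,6Z)-7-iodo-3-methylocta-2,6-dien-1-yl acetate
Product: 16 (2E,6Z)-7-iodo-3-methylocta-2,6-dien-1-ol
Conditions: K2CO3 (cat.), MeOH, 0 °C → rt
Reagents that add atoms: none
Why: Base-catalysed transesterification removes the acetate under conditions to which both alkenes and the alkenyl iodide are indifferent.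

Step 12
Reactants: 16 (2E,6Z)-7-iodo-3-methylocta-2,6-dien-1-ol
Product: 17 (2E,6Z)-7-iodo-3-methylocta-2,6-dienal
Conditions: MnO2 (activated), CH2Cl2, rt
Reagents that add atoms: none
Why: Allylic oxidation with MnO2 is neutral and stops at the enal with the E geometry kept.

Step 13
Reactants: 17 (2E,6Z)-7-iodo-3-methylocta-2,6-dienal
Product: 18 (3E,7Z)-8-iodo-4-methylnona-1,3,7-triene
Conditions: MePPh3Br (slight excess over base), nBuLi, THF, 0 °C; then 17, −78 °C → rt
Reagents that add atoms: methyltriphenylphosphonium bromide, C[P+](c1ccccc1)(c1ccccc1)c1ccccc1.[Br-]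
Why: Wittig methylenation adds C5 as a terminal CH2, the non-stabilised ylide adding 1,2 to the enal without disturbing the E C7=C8 geometry or the alkenyl iodide.

Step 14
Reactants: 18 (3E,7Z)-8-iodo-4-methylnona-1,3,7-triene
Product: 20 (3E,7Z)-8-iodo-4-methylnona-3,7-dien-1-ol, via B-alkyl-9-BBN adduct 19 (not isolated)
Conditions: 9-BBN, THF, 0 °C → rt; then NaOH, H2O2, 0 °C
Reagents that add atoms: hydrogen peroxide, OO
Why: In this Brown hydroboration–oxidation 9-BBN adds to the only monosubstituted alkene with boron on the terminal carbon C5, ignores the trisubstituted alkene and the iodoalkene, and alkaline peroxide replaces boron by hydroxyl.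

Step 15
Reactants: 20 (3E,7Z)-8-iodo-4-methylnona-3,7-dien-1-ol
Product: 21 (2Z,6E)-2,9-diiodo-6-methylnona-2,6-diene
Conditions: I2, PPh3, imidazole, CH2Cl2, 0 °C
Reagents that add atoms: iodine, II
Why: Appel-type iodination converts the primary alcohol by SN2 under nearly neutral conditions that do not provoke elimination to the diene.

Step 16
Reactants: 22 methyl bis(2,2,2-trifluoroethyl)phosphonoacetate; 21 (2Z,6E)-2,9-diiodo-6-methylnona-2,6-diene
Product: 24 methyl (5E,9Z)-2-[bis(2,2,2-trifluoroethoxy)phosphoryl]-10-iodo-6-methylundeca-5,9-dienoate, via sodium phosphonoacetate 23 (not isolated)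
Conditions: 22 (excess), NaH, DMF, 0 °C; then 21, rt → 45 °C
Reagents that add atoms: none
Why: SN2 C-alkylation of the soft, weakly basic phosphonoacetate carbanion forms C4–C5 at the primary iodide only, the alkenyl iodide being inert to substitution and the excess of 22 holding back a second alkylation.

Step 17
Reactants: 24 methyl (5E,9Z)-2-[bis(2,2,2-trifluoroethoxy)phosphoryl]-10-iodo-6-methylundeca-5,9-dienoate; 12 (3R)-8-hydroxy-8-methyl-4-methylidene-3-[2-(4,4,5,5-tetramethyl-1,3,2-dioxaborolan-2-yl)ethyl]nonanal
Product: 26 methyl (2Z,5R)-10-hydroxy-2-[(3E,7Z)-8-iodo-4-methylnona-3,7-dien-1-yl]-10-methyl-6-methylidene-5-[2-(4,4,5,5-tetramethyl-1,3,2-dioxaborolan-2-yl)ethyl]undec-2-enoate, via potassium phosphonate carbanion 25 (not isolated)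
Conditions: 24 (slight excess), KN(SiMe3)2, 18-crown-6, THF, −78 °C; then 12, −78 °C
Reagents that add atoms: none
Why: In the Still–Gennari olefination the electron-poor bis(trifluoroethyl) phosphonate with a dissociated potassium ion makes collapse of the kinetic adduct faster than its reversal, which should place the ester cis to C2 (Z C3=C4), and neither the boronate, the tertiary alcohol nor C1 reacts with the stabilised carbanion.

Step 18
Reactants: 26 seco pinacol boronate (as named in step 17)
Product: 27 potassium trifluoroborate of the seco chain (C13–BF3K, Z C12 alkenyl iodide, Z enoate, 1R)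
Conditions: KHF2 (4.5 M aq.), MeOH, rt, PTFE vessel; repeated evaporation with aq. MeOH; extraction into acetone
Reagents that add atoms: potassium hydrogen difluoride, [K+].[F-].F
Why: Fluoride exchange at boron with KHF2 is driven by the strength of the B–F bonds and by azeotropic removal of pinacol, and leaves ester, alkenes, alkenyl iodide and free carbinol unchanged.

Step 19
Reactants: 27 potassium trifluoroborate of the seco chain
Product: 28 target, methyl ester of the (1R,3Z,7E,11Z)-cembratriene acid bearing the 6-hydroxy-6-methylhept-1-en-2-yl group on C1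
Conditions: PdCl2(dppf)·CH2Cl2 (15–20 mol %), Cs2CO3, degassed THF/H2O 10:1, 70 °C, 27 added by syringe pump over 12 h to about 1 mM final concentration
Reagents that add atoms: none
Why: Zerovalent palladium formed from PdCl2(dppf) inserts into the C12–I bond with retention, slow hydrolysis of the trifluoroborate releases the C13 boronic acid, its oxygen-bridged complex with palladium hands over the primary alkyl group, and reductive elimination makes C12–C13. The closest known reaction type is the B-alkyl Suzuki–Miyaura macrocyclisation, together with the coupling of potassium primary-alkyltrifluoroborates with alkenyl halides under the same catalyst and base. The 14-membered ring closes end to end in the sp3–sp2 reductive elimination from a 15-membered palladacycle, helped by pseudo-high dilution and by three planar alkenes that remove rotors from the chain. No stereocentre is created: C1 is remote and untouched, and the Z geometry of C11=C12 is inherited from the iodide because oxidative addition and reductive elimination both keep configuration. The step needs cyclisation over oligomerisation, and coupling over β-hydride loss and over 5-exo carbopalladation of C7=C8. Slow addition, the chelating wide-bite-angle dppf (fast reductive elimination, no free site for an alkene) and carbonate as base (methyl ester kept) provide for this.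

Compound list
1 | 3-methylbutane-1,3-diol | CC(C)(O)CCO | starting material
2 | 4-bromo-2-methylbutan-2-ol | CC(C)(O)CCBr | intermediate
3 | [(4-bromo-2-methylbutan-2-yl)oxy]triethylsilane | CC[Si](CC)(CC)OC(C)(C)CCBr | intermediate
4 | (R)-(+)-limonene | CC1=CC[C@@H](CC1)C(C)=C | starting material
5 | 10-lithiolimonene, {2-[(1R)-4-methylcyclohex-3-en-1-yl]prop-2-en-1-yl}lithium | [Li]CC(=C)[C@@H]1CCC(C)=CC1 | intermediate
6 | triethyl({2-methyl-6-[(1R)-4-methylcyclohex-3-en-1-yl]hept-6-en-2-yl}oxy)silane | CC1=CC[C@@H](CC1)C(=C)CCCC(C)(C)O[Si](CC)(CC)CC | intermediate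
7 | (3R)-8-methyl-4-methylidene-3-(3-oxobutyl)-8-(triethylsilyloxy)nonanal | O=CC[C@@H](CCC(C)=O)C(=C)CCCC(C)(C)O[Si](CC)(CC)CC | intermediate
8 | (5R)-5-(2,2-dimethoxyethyl)-10-hydroxy-10-methyl-6-methylideneundecan-2-one | COC(OC)C[C@@H](CCC(C)=O)C(=C)CCCC(C)(C)O | intermediate
9 | (4R)-4-(2,2-dimethoxyethyl)-9-hydroxy-9-methyl-5-methylidenedecanoic acid | COC(OC)C[C@@H](CCC(=O)O)C(=C)CCCC(C)(C)O | intermediate
10 | N-acyloxyphthalimide of acid 9 | COC(OC)C[C@@H](CCC(=O)ON1C(=O)c2ccccc2C1=O)C(=C)CCCC(C)(C)O | intermediate
11 | (7R)-9,9-dimethoxy-2-methyl-6-methylidene-7-[2-(4,4,5,5-tetramethyl-1,3,2-dioxaborolan-2-yl)ethyl]nonan-2-ol | COC(OC)C[C@@H](CCB1OC(C)(C)C(C)(C)O1)C(=C)CCCC(C)(C)O | intermediate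
12 | (3R)-8-hydroxy-8-methyl-4-methylidene-3-[2-(4,4,5,5-tetramethyl-1,3,2-dioxaborolan-2-yl)ethyl]nonanal | O=CC[C@@H](CCB1OC(C)(C)C(C)(C)O1)C(=C)CCCC(C)(C)O | intermediate
13 | geranyl acetate | CC(C)=CCC/C(C)=C/COC(C)=O | starting material
14 | (2E)-3-methyl-6-oxohex-2-en-1-yl acetate | O=CCC/C(C)=C/COC(C)=O | intermediate
15 | (2E,6Z)-7-iodo-3-methylocta-2,6-dien-1-yl acetate | CC(=O)OC/C=C(\C)CC/C=C(/C)I | intermediate
16 | (2E,6Z)-7-iodo-3-methylocta-2,6-dien-1-ol | OC/C=C(\C)CC/C=C(/C)I | intermediate
17 | (2E,6Z)-7-iodo-3-methylocta-2,6-dienal | O=C/C=C(\C)CC/C=C(/C)I | intermediate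
18 | (3E,7Z)-8-iodo-4-methylnona-1,3,7-triene | C=C/C=C(\C)CC/C=C(/C)I | intermediate
19 | 9-[(3E,7Z)-8-iodo-4-methylnona-3,7-dien-1-yl]-9-borabicyclo[3.3.1]nonane | C1CC2CCCC(C1)B2CC/C=C(\C)CC/C=C(/C)I | intermediate
20 | (3E,7Z)-8-iodo-4-methylnona-3,7-dien-1-ol | OCC/C=C(\C)CC/C=C(/C)I | intermediate
21 | (2Z,6E)-2,9-diiodo-6-methylnona-2,6-diene | ICC/C=C(\C)CC/C=C(/C)I | intermediate
22 | methyl bis(2,2,2-trifluoroethyl)phosphonoacetate | COC(=O)CP(=O)(OCC(F)(F)F)OCC(F)(F)F | starting material
23 | sodium salt of 22 | COC(=O)[CH-]P(=O)(OCC(F)(F)F)OCC(F)(F)F.[Na+] | intermediate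
24 | methyl (5E,9Z)-2-[bis(2,2,2-trifluoroethoxy)phosphoryl]-10-iodo-6-methylundeca-5,9-dienoate (racemic at C4, centre lost in step 17) | COC(=O)C(CC/C=C(\C)CC/C=C(/C)I)P(=O)(OCC(F)(F)F)OCC(F)(F)F | intermediate
25 | potassium salt of 24 | COC(=O)[C-](CC/C=C(\C)CC/C=C(/C)I)P(=O)(OCC(F)(F)F)OCC(F)(F)F.[K+] | intermediate
26 | seco C13 pinacol boronate with Z C12 alkenyl iodide, Z C3=C4 enoate, E C7=C8, 1R, free C20 carbinol | C=C(CCCC(C)(C)O)[C@H](CCB1OC(C)(C)C(C)(C)O1)C/C=C(\C(=O)OC)CC/C=C(\C)CC/C=C(/C)I | intermediate
27 | seco C13 potassium trifluoroborate, otherwise as 26 | C=C(CCCC(C)(C)O)[C@H](CC[B-](F)(F)F)C/C=C(\C(=O)OC)CC/C=C(\C)CC/C=C(/C)I.[K+] | intermediate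
28 | CNP0326472.1, 14-membered carbocycle, 1R, 3Z, 7E, 11Z | C=C(CCCC(C)(C)O)[C@H]1C/C=C(\C(=O)OC)CC/C=C(\C)CC/C=C(/C)CC1 | target

Total step count: 19.
Longest linear sequence: 11 steps (steps 1–8, then 17–19). The geranyl branch (steps 9–16, then 17–19) is equally long.

Steps most likely to fail

1. Step 19 (ring closure).
   - What may go wrong: alkyl transfer within the dilute chain may be slow. Coupling between molecules, protodeboronation, β-hydride loss or 5-exo carbopalladation of the C7=C8 alkene by the alkenylpalladium intermediate may then take over.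
   - Fallback: the C12–C13 bond is made between two molecules at ordinary concentration, and the ring is closed instead at C3=C4 by an intramolecular Still–Gennari olefination. The fallback sets out from 11 and 20 and comes back at 28.
   - Course: KHF2 in aqueous MeOH turns 11 into the potassium trifluoroborate acetal F1. PdCl2(dppf)·CH2Cl2 and Cs2CO3 in THF/H2O couple F1 with the alkenyl iodide 20 to the diol acetal F2. I2, PPh3 and imidazole convert its primary alcohol into the primary iodide F3. The sodium salt 23 is alkylated with F3 to the phosphonate acetal F4. 1 M HCl in THF frees the phosphonate aldehyde F5. Slow addition of F5 to K2CO3 and 18-crown-6 in toluene closes the Z enoate and gives 28.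

2. Step 7 (decarboxylative borylation).
   - What may go wrong: LiOH may hydrolyse the active ester, or the C13 radical may be reduced or undergo a hydrogen shift before boron is delivered.
   - Fallback: the acetyl arm is cut to a vinyl group and boron is brought in by catalysed hydroboration. The fallback sets out from 6 and comes back at 11.
   - Course: ozonolysis of 6 in CH2Cl2/MeOH as in step 4 is followed, without a reductant, by TsOH. This acetalises the aldehyde and removes the silyl group but keeps the α-methoxy hydroperoxide acetal F6. FeSO4·7H2O and Cu(OAc)2·H2O in MeOH then cleave the O–O bond, the alkoxyl radical loses methyl acetate by β-scission, and Cu(OAc)2 oxidises the primary C13 radical to the vinyl acetal F7. Anti-Markovnikov hydroboration with HBpin and [Ir(cod)Cl]2/dppm takes the monosubstituted alkene ahead of the 1,1-disubstituted one and gives 11.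

3. Step 10 (iodoethylidenation).
   - What may go wrong: low conversion of the aldehyde, loss of iodine from the ylide, or erosion of the Z geometry.
   - Fallback: the halogen-bearing carbon is installed first and the methyl group second. The fallback sets out from 14 and comes back at 16.
   - Course: Ramirez olefination (CBr4, PPh3) gives the dibromoalkene acetate F8, and K2CO3 in MeOH gives the dibromoalkene alcohol F9, which no longer carries an allylic leaving group. Negishi coupling with Me2Zn and PdCl2(DPEphos) replaces only the less hindered bromine trans to the chain and gives the Z bromoalkene alcohol F10. A copper-catalysed Finkelstein exchange (CuI, NaI, N,N'-dimethylethylenediamine, dioxane, heat) with retention gives 16.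

Further compounds
F1 | step 19 | potassium [(3R)-3-(2,2-dimethoxyethyl)-8-hydroxy-8-methyl-4-methylidenenonyl]trifluoroborate | COC(OC)C[C@@H](CC[B-](F)(F)F)C(=C)CCCC(C)(C)O.[K+]
F2 | step 19 | (3E,7Z,11R)-11-(2,2-dimethoxyethyl)-4,8,16-trimethyl-12-methylideneheptadeca-3,7-diene-1,16-diol | OCC/C=C(\C)CC/C=C(/C)CC[C@H](CC(OC)OC)C(=C)CCCC(C)(C)O
F3 | step 19 | primary C5 iodide derived from F2 | ICC/C=C(\C)CC/C=C(/C)CC[C@H](CC(OC)OC)C(=C)CCCC(C)(C)O
F4 | step 19 | bis(2,2,2-trifluoroethyl) phosphonate acetal (C4 phosphonoacetate alkylated with F3) | COC(=O)C(CC/C=C(\C)CC/C=C(/C)CC[C@H](CC(OC)OC)C(=C)CCCC(C)(C)O)P(=O)(OCC(F)(F)F)OCC(F)(F)F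
F5 | step 19 | phosphonate aldehyde (C3 aldehyde, C4 phosphonoacetate) | COC(=O)C(CC/C=C(\C)CC/C=C(/C)CC[C@H](CC=O)C(=C)CCCC(C)(C)O)P(=O)(OCC(F)(F)F)OCC(F)(F)F
F6 | step 7 | α-methoxy hydroperoxide acetal (mixture at the peroxy carbon) | COC(OC)C[C@@H](CCC(C)(OC)OO)C(=C)CCCC(C)(C)O
F7 | step 7 | (7S)-7-ethenyl-9,9-dimethoxy-2-methyl-6-methylidenenonan-2-ol | COC(OC)C[C@@H](C=C)C(=C)CCCC(C)(C)O
F8 | step 10 | (2E)-7,7-dibromo-3-methylhepta-2,6-dien-1-yl acetate | CC(=O)OC/C=C(\C)CCC=C(Br)Br
F9 | step 10 | (2E)-7,7-dibromo-3-methylhepta-2,6-dien-1-ol | OC/C=C(\C)CCC=C(Br)Br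
F10 | step 10 | (2E,6Z)-7-bromo-3-methylocta-2,6-dien-1-ol | OC/C=C(\C)CC/C=C(/C)Br
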